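## Structural features

The target is an achiral, open-chain 2-arylglycerol derivative: a tertiary carbinol carbon C8 carries a free hydroxyl (O8), a benzene ring and two identical arms, C9H2 and C10H2, each esterified on oxygen with 2-methylpropanoic acid. The only ring is a 1,2,4-trisubstituted benzene in which C1 is bonded to C8, C2 bears the methoxy group and C4 the methyl group. Because the two oxymethylene arms are the same, C8 is not a stereocentre and no stereocentres stand next to each other; intermediates in which the arms differ are chiral, are carried as racemates and converge on the achiral target. The fragile groups are the two esters and the tertiary benzylic hydroxyl: the esters would not survive organomagnesium reagents or basic peroxide and can migrate to O8 under base, and the hydroxyl ionises easily under acid because the ortho-methoxy and para-methyl groups stabilise a cation at C8. The real difficulty is the assembly of a crowded, fully substituted C8 next to an ortho substituent with oxygen on C8, C9 and C10, which means two 1,2-dioxygenated relationships that chemistry of normal polarity cannot make. A second issue is telling the two primary hydroxyls from the tertiary one at the end. The key step exploits the fact that C8 and C9 both correspond to carbonyl carbons, the formyl carbon of an aryl aldehyde and formaldehyde, so that the C8–C9 bond can be made by inverting the polarity of C8 with a carbene catalyst; C8 then reverts to an electrophilic ketone carbon that accepts C10.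

## Logic of the disconnections

10 to 8 and 9. The two acyl–oxygen bonds on the oxygens of C9 and C10 are cut. They go first because esters would not survive the organomagnesium and peroxide chemistry that builds C8–C10, and because both are the same, so that one reagent, 9, installs them together. The gain is a symmetrical, ester-free precursor, 8. The forward step has to acylate two primary hydroxyls and leave the tertiary benzylic O8–H untouched; the crowding at C8 should ensure this.

8 to 7. The C10–O bond is exchanged for a C10–Si bond. An oxygen-bearing carbanion at C10 cannot be used as such, whereas an alkoxysilyl group makes that carbon nucleophilic and is later replaced by hydroxyl. The gain is that C10 becomes the carbon of an easily made organometallic partner. The demand is that oxidation of the C–Si bond outruns Peterson elimination of the β-hydroxysilane unit of 7.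

7 to 4 and 6 (6 from 5). The C8–C10 bond is cut. C8 is a carbinol carbon, so its natural precursor is a ketone, and 4 offers exactly this with the hydroxyl on C9 already in place. The gain is one carbon less and a commercial silane, 5, as the source of 6. The forward addition must tolerate the free hydroxyl of 4, which costs one equivalent of 6 and saves a protecting group, and it must be faster than enolisation toward C9.

4 to 1 and 2 (through 3). The C8–C9 bond is cut. Both atoms are carbonyl carbons in the fragments, so the bond can form only if one of them changes polarity. C8 is chosen because its aldehyde, 1, can be turned catalytically into the nucleophile 3, while 2 is the best possible acceptor. The gain is maximal: both fragments are catalogue chemicals and no precursor synthesis is needed. The forward step demands cross- over homo-coupling with donor and acceptor roles correctly assigned.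

## Other disconnections considered

Alternative 1: The cut goes through the benzene ring itself, at C1–C2 and C5–C6.
- Forward key step: the ketene-acetal diene (1Z)-1-methoxy-3-methyl-1-(trimethylsilyloxy)buta-1,3-diene A1 would add in a Diels–Alder reaction to the ynone 2-oxobut-3-yn-1-yl 2-methylpropanoate A2. The nucleophilic CH2 terminus of A1 bonds to the β-carbon of A2 and the ketal carbon to the α-carbon. The cyclohexadiene aromatises by expelling its ketal methoxy group and, after desilylation, gives the phenol 2-(2-hydroxy-4-methylphenyl)-2-oxoethyl 2-methylpropanoate A3.
- In its favour: the matched polarity of the partners should fix the 1,2,4-pattern without isomers; C8, C9 and one ester arrive together; the free phenol would be a handle for analogues with other ether groups.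
- Against it here: the arene with exactly this substitution can be bought ready-made in 1, so ring construction spends steps on a solved problem. A2 is not a catalogue compound and is a polymerisation-prone Michael acceptor. A3 still needs O-methylation under base next to a migration-prone α-acyloxy ketone. C10 must then be added to the ketone in the presence of an ester, which excludes the magnesium reagent 6 or costs the ester.
- Comparison: on structure, both plans pass through an aryl ketone with oxygen on C9, and the alternative is the better in that C9 is already acylated. On mechanism, a thermal, catalyst-free cycloaddition of polarity-matched partners is the equal of the carbene step in reliability, and its regiocontrol is arguably firmer than the cross- versus homo-coupling control of the chosen plan. On step economy it is clearly behind: two partners must be made, and methylation, C10 introduction, oxidation and a second acylation still follow, roughly double the four steps of the chosen route.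

Alternative 2: Both C8–C9 and C8–C10 are cut at once, so that C8 becomes the carbonyl carbon of methyl 2-methoxy-4-methylbenzoate A4.
- Forward key step: A4 would take up two equivalents of the silylmethyl Grignard reagent 6 in the presence of anhydrous CeCl3 to give 1,3-bis[isopropoxy(dimethyl)silyl]-2-(2-methoxy-4-methylphenyl)propan-2-ol A5. A twofold Tamao–Fleming oxidation would lead to 8, and the same final acylation follows.
- In its favour: it uses the mirror symmetry of the target and installs both arms with one reagent in one flask. It would reach the target in three steps, one fewer than the chosen plan, so on step economy it is the better route. No cross-selectivity problem arises.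
- Against it: the intermediate α-silyl ketone is enolisable and can stall the second addition, which is why stoichiometric, rigorously dried CeCl3 is needed. A5 carries two silyl groups β to a tertiary benzylic alkoxide on an electron-rich ring, the arrangement that Peterson elimination to an allylsilane exploits, so the exposure to this loss is double that of 7. Two C–Si bonds must be oxidised completely.
- Comparison: structurally the two plans meet at 8 and are equal from there on. Mechanistically the alternative treats C8 as a double electrophile, whereas the chosen plan first inverts C8 to a nucleophile under catalytic, metal-free conditions and then uses it as an electrophile once; this halves the silicon and magnesium load and exposes only one β-hydroxysilane. In step count the alternative wins by one, and it would be the natural replacement if the carbene step proved unworkable.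

Alternative 3: The cut removes both C8–O8 and C8–C9, leaving C8 as the carbene carbon of tert-butyl 2-diazo-2-(2-methoxy-4-methylphenyl)acetate A6, with C10 present as the ester carbonyl.
- Forward key step: Rh2(OAc)4 would convert A6 into a rhodium carbenoid, and water A7 would add to give an oxonium ylide. Formaldehyde (from 2) would intercept the ylide in an aldol-type step before the 1,2-proton shift, giving racemic tert-butyl 2,3-dihydroxy-2-(2-methoxy-4-methylphenyl)propanoate A8. Hydride reduction of the ester would then give 8.
- In its favour: two bonds at the crowded C8, one C–O and one C–C, form in a single neutral operation, a better bond count per step than the chosen key step. All of C8–C10 are in place afterwards.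
- Against it: A6 requires an arylacetate precursor and a diazo transfer with a sulfonyl azide, both energetic materials. Simple formal O–H insertion competes with the three-component pathway and would give a product lacking C9. Formaldehyde is largely hydrated in the presence of A7 and is not among the activated acceptors for which such ylide trapping is well established. C10 enters at the carboxyl level and has to be reduced with a strong hydride, and the tert-butyl group is discarded.
- Comparison: on structure, the stereocentre at C8 in A8 is formed as a racemate and vanishes on reduction, just as it does for 7, so the plans are equal there. On mechanism, both are mild catalytic unions with formaldehyde as acceptor, but the carbenoid route has two competing channels where the carbene route has one. On step economy the alternative needs at least five steps (precursor ester, diazo transfer, key step, reduction, acylation) against four, and it is the less safe.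

Key step: step 1

Remark on the chemistry: the two oxymethylene arms are constitutionally identical, so the target is achiral; paraformaldehyde 2 is counted as monomeric formaldehyde in the atom balance; the substitution patterns of 1, 4 and the target agree and need no correction.

## Route

Step 1
Reactants: 1 2-methoxy-4-methylbenzaldehyde; 2 paraformaldehyde
Product: 4 2-hydroxy-1-(2-methoxy-4-methylphenyl)ethan-1-one, via Breslow enaminol 3 (not isolated)
Conditions: 3-ethylbenzothiazolium bromide (10 mol %), iPr2NEt (10 mol %), (CH2O)n (5 equiv), THF, 60 °C, sealed tube
Reagents that add atoms: none
Why: iPr2NEt deprotonates the benzothiazolium salt at C2 to the free carbene, which attacks the formyl carbon of 1; a proton shift converts the adduct into the Breslow enaminol 3, whose C8 is now nucleophilic (an acyl-anion equivalent). 3 adds through C8 to monomeric formaldehyde, set free from 2 at 60 °C, and so forms the C8–C9 bond; proton transfer to the new alkoxide and expulsion of the carbene then deliver the ketone 4 and regenerate the catalyst. The closest known reaction type is the carbene-catalysed cross-benzoin hydroxymethylation of aldehydes with paraformaldehyde. No ring is closed, and no stereocentre results because C8 ends as a carbonyl carbon and C9 as a CH2 group. The step needs chemoselectivity for cross- over homo-coupling with 1 as the donor: formaldehyde, unhindered, highly electrophilic and used in excess, is by far the better acceptor, while homo-benzoin of 1 is slowed by the ortho-methoxy group and the electron-rich ring and is reversible, so that any homo-adduct should feed back into the cross pathway. The product 4 has no formyl hydrogen and a deactivated, hindered carbonyl, so it can neither form a Breslow intermediate nor serve as an acceptor, and should accumulate.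

Step 2
Reactants: 4 2-hydroxy-1-(2-methoxy-4-methylphenyl)ethan-1-one; 5 (chloromethyl)(isopropoxy)dimethylsilane
Product: 7 3-[isopropoxy(dimethyl)silyl]-2-(2-methoxy-4-methylphenyl)propane-1,2-diol (racemic), via Grignard reagent 6 (not isolated)
Conditions: 5 (3.5 equiv), Mg, BrCH2CH2Br (cat.), THF, reflux; then 4, THF, 0 °C to rt; sat. aq. NH4Cl, 0 °C; crude used directly
Reagents that add atoms: none
Why: Grignard addition of a silylmethyl hydroxymethyl-anion equivalent to a ketone: the first equivalent of 6 removes the hydroxyl proton of 4, the magnesium alkoxide chelates and activates the carbonyl oxygen, and a second equivalent adds to C8; the α-silyl carbanion is only weakly basic, so addition should outpace enolisation, and C8 is formed as a racemic stereocentre that disappears again in step 3.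

Step 3
Reactants: 7 3-[isopropoxy(dimethyl)silyl]-2-(2-methoxy-4-methylphenyl)propane-1,2-diol (racemic)
Product: 8 2-(2-methoxy-4-methylphenyl)propane-1,2,3-triol
Conditions: 30% aq. H2O2, KF, KHCO3, THF/MeOH (1:1), rt to 40 °C; then aq. Na2S2O3
Reagents that add atoms: hydrogen peroxide, OO
Why: Tamao–Fleming oxidation: fluoride and bicarbonate activate the alkoxysilane, hydroperoxide attacks silicon and C10 migrates from silicon to oxygen, so the C10–Si bond becomes C10–OH; the buffered, nearly neutral medium should spare the β-hydroxysilane from Peterson elimination and leaves the anisole ring alone, and C8 becomes achiral again.

Step 4
Reactants: 8 2-(2-methoxy-4-methylphenyl)propane-1,2,3-triol; 9 isobutyric anhydride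
Product: 10 2-hydroxy-2-(2-methoxy-4-methylphenyl)propane-1,3-diyl bis(2-methylpropanoate)
Conditions: (iPrCO)2O (2.2 equiv), Et3N, DMAP (5 mol %), CH2Cl2, 0 °C; aq. NaHCO3 work-up
Reagents that add atoms: none
Why: DMAP-catalysed acylation by an anhydride: the two primary hydroxyls react fast, whereas the tertiary benzylic hydroxyl on the fully substituted C8 is too hindered to be acylated at 0 °C by a small excess of 9; the bicarbonate work-up without mineral acid protects the acid-labile benzylic carbinol.

## Compound list

1 | 2-methoxy-4-methylbenzaldehyde | COc1cc(C)ccc1C=O | starting material
2 | paraformaldehyde (counted as formaldehyde) | C=O | starting material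
3 | Breslow enaminol, (3-ethyl-1,3-benzothiazol-2(3H)-ylidene)(2-methoxy-4-methylphenyl)methanol | CCN1C(=C(O)c2ccc(C)cc2OC)Sc2ccccc21 | intermediate
4 | 2-hydroxy-1-(2-methoxy-4-methylphenyl)ethan-1-one | COc1cc(C)ccc1C(=O)CO | intermediate
5 | (chloromethyl)(isopropoxy)dimethylsilane | CC(C)O[Si](C)(C)CCl | starting material
6 | {[isopropoxy(dimethyl)silyl]methyl}magnesium chloride | CC(C)O[Si](C)(C)C[Mg]Cl | intermediate
7 | 3-[isopropoxy(dimethyl)silyl]-2-(2-methoxy-4-methylphenyl)propane-1,2-diol (racemic) | COc1cc(C)ccc1C(O)(CO)C[Si](C)(C)OC(C)C | intermediate
8 | 2-(2-methoxy-4-methylphenyl)propane-1,2,3-triol (achiral) | COc1cc(C)ccc1C(O)(CO)CO | intermediate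
9 | isobutyric anhydride | CC(C)C(=O)OC(=O)C(C)C | starting material
10 | 2-hydroxy-2-(2-methoxy-4-methylphenyl)propane-1,3-diyl bis(2-methylpropanoate) (achiral) | COc1cc(C)ccc1C(O)(COC(=O)C(C)C)COC(=O)C(C)C | target

Total step count: 4. Longest linear sequence: 4 steps (1 to 4 to 7 to 8 to 10).

## Steps least certain to work

Step 1 (key step).
- What may go wrong: self-condensation of formaldehyde on the carbene (formose-type oligomerisation), which would consume the acceptor and tie up the catalyst, combined with slow formation of 3 from an electron-rich, ortho-substituted aldehyde. A further drain is a second, base-mediated hydroxymethylation at C9 of 4 by the excess formaldehyde.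
- Why: benzothiazolium-derived carbenes also activate formaldehyde as a donor, and 1 is a weak electrophile.
- Fallback, from 1 back to 4, using a stoichiometric acyl-anion equivalent in place of catalysis: 1 would be condensed with propane-1,3-dithiol (BF3·OEt2, CH2Cl2) to 2-(2-methoxy-4-methylphenyl)-1,3-dithiane F1. Deprotonation with n-BuLi in THF and quenching with dry formaldehyde (from 2) would give [2-(2-methoxy-4-methylphenyl)-1,3-dithian-2-yl]methanol F2. Alkylative hydrolysis (MeI, CaCO3, aqueous MeCN) would release 4.

Step 2.
- What may go wrong: incomplete addition to the chelated, ortho-substituted and alkoxide-deactivated ketone, with enolisation toward C9 returning 4 on work-up; premature Peterson-type loss of silicon if the quench turns acidic.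
- Why: the reagent is bulky and the carbonyl is both hindered and electron-rich.
- Fallback, from 4 back to 8, replacing the carbanion by an ylide and bypassing step 3 as well: Wittig methylenation of 4 with excess Ph3P=CH2 (from Ph3PCH3Br and KOtBu, THF) would give 2-(2-methoxy-4-methylphenyl)prop-2-en-1-ol F3. Catalytic dihydroxylation (K2OsO4·2H2O, N-methylmorpholine N-oxide, acetone/water) would then give 8.

Step 3.
- What may go wrong: fluoride- or base-triggered Peterson elimination of the β-hydroxysilane competing with the silicon-to-oxygen migration; loss of the very polar triol to the aqueous phase on extraction.
- Why: the tertiary alkoxide at C8 sits β to silicon and is benzylic to an electron-rich ring.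
- Fallback, from 4 back to 8, unveiling the C10 oxygen by alkene cleavage without any C–Si oxidation: addition of excess vinylmagnesium bromide to 4 (THF, 0 °C) would give racemic 2-(2-methoxy-4-methylphenyl)but-3-ene-1,2-diol F4. Ozonolysis at −78 °C in CH2Cl2/MeOH with a dye end-point indicator, followed by NaBH4 in the same flask, would cut the vinyl group down to the hydroxymethyl group of 8.

## Further compounds

F1 | step 1 | 2-(2-methoxy-4-methylphenyl)-1,3-dithiane | COc1cc(C)ccc1C1SCCCS1
F2 | step 1 | [2-(2-methoxy-4-methylphenyl)-1,3-dithian-2-yl]methanol | COc1cc(C)ccc1C1(CO)SCCCS1
F3 | step 2 | 2-(2-methoxy-4-methylphenyl)prop-2-en-1-ol | COc1cc(C)ccc1C(=C)CO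
F4 | step 3 | 2-(2-methoxy-4-methylphenyl)but-3-ene-1,2-diol (racemic) | COc1cc(C)ccc1C(O)(CO)C=C
A1 | alternative 1 | (1Z)-1-methoxy-3-methyl-1-(trimethylsilyloxy)buta-1,3-diene | C=C(C)/C=C(/OC)O[Si](C)(C)C
A2 | alternative 1 | 2-oxobut-3-yn-1-yl 2-methylpropanoate | C#CC(=O)COC(=O)C(C)C
A3 | alternative 1 | 2-(2-hydroxy-4-methylphenyl)-2-oxoethyl 2-methylpropanoate | CC(C)C(=O)OCC(=O)c1ccc(C)cc1O
A4 | alternative 2 | methyl 2-methoxy-4-methylbenzoate | COC(=O)c1ccc(C)cc1OC
A5 | alternative 2 | 1,3-bis[isopropoxy(dimethyl)silyl]-2-(2-methoxy-4-methylphenyl)propan-2-ol (achiral) | COc1cc(C)ccc1C(O)(C[Si](C)(C)OC(C)C)C[Si](C)(C)OC(C)C
A6 | alternative 3 | tert-butyl 2-diazo-2-(2-methoxy-4-methylphenyl)acetate | COc1cc(C)ccc1C(=[N+]=[N-])C(=O)OC(C)(C)C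
A7 | alternative 3 | water | O
A8 | alternative 3 | tert-butyl 2,3-dihydroxy-2-(2-methoxy-4-methylphenyl)propanoate (racemic) | CC(C)(C)OC(=O)C(O)(CO)c1ccc(C)cc1OC
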